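The larch run is this same flask, read up to 5.00 d, and I want it at 12 d.

the same everywhere: left-handed substrate 0.050 M; right-handed substrate 0.050 M; reagent 0.125 M; added ligand 6.4 mM
- larch: catalyst 5 mM; the very flask that is asked about, followed so far
- flask: catalyst 5.0 mM; time 12 d

- larch (time / d: left-handed product / %, right-handed product / %): 1.25: 32, 21; 2.50: 36, 32; 4.00: 44, 41; 5.00: 44, 43

(standard deviation of a reading: 2 percentage points)

- catalyst is single-handed; left-handed substrate and right-handed substrate are mirror images of each other, charged as a racemate, each of them at the stated concentration
- the numbers in the tables scatter by 2 percentage points (one standard deviation)

* concentration of left-handed product at 12 d, in M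
* concentration of right-handed product at 12 d, in M
* concentration of reagent at 12 d, in M

1. I count turnovers, taking one reagent per substrate converted. The cover, the reagent charge as a fraction of the two substrates charged together, is 1.25.

2. Upper bound: the cover is above 1, so the substrates are the limiting reagent. The two products together reach at most the whole charge, and reagent keeps at least 0.250 of the substrate charge.

3. The larch readings leave 32.0% unconverted at 2.50 d and 13.0% at 5.00 d, each with its scatter. Over that stretch, by those readings, reagent stands at most at 0.570 of the substrate charge. I assume the remainder falls in proportion to reagent, so dividing by that highest level gives a low pace of 0.632 /d per unit of reagent.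

4. Lower bound, a reckoning that carries the scatter of those readings: taking the catalyst as still working and reagent as held at its floor of 0.250, I reckon the remainder at 12 d at 4.30%. The products together then hold 95.7%, which I take as the lower end of my bracket.

5. The forecast gives 0.047 M of left-handed product, 0.046 M of right-handed product and 0.032 M of reagent, on the ground that “Mirror-image reactions would share the same plateau”, and its products together make 93.0%, just below my bracket.

6. The flask gives 0.0484 M of left-handed product, 0.0482 M of right-handed product and 0.0284 M of reagent.

    reagent + catalyst + right-handed substrate → catalyst + right-handed product (k = 3.10 × 10⁻⁴ /M²/s)
    left-handed product ⇌ right-handed product (k = 1.90 × 10⁻⁵ /s)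
    catalyst + added ligand ⇌ idle complex (K = 57.0 /M, k = 0.00200 /M/s)
    left-handed substrate ⇌ right-handed substrate (k = 1.10 × 10⁻⁵ /s)
    reagent + catalyst + left-handed substrate → catalyst + left-handed product (k = 0.0450 /M²/s)

Together the products hold 96.6% of the charge, inside my bracket. They stand at 48.4% and 48.2%, and their relaxation half-life of 0.211 d is short against 12 d. The cover less those products leaves 0.284 of the substrate charge, which is 22.7% of reagent's own charge; the flask holds 23%. A neighbour flask charged with 0.031 M of reagent has a cover of 0.310. There reagent is the first to run out, down to 0.14% of its charge, and the products together hold 0.310 of the substrate charge.

The readings stem from a simulated flask on assumed constants, noise included.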